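**Strategy.** The route rests on cutting both pyrrole rings at C3–C3a and N1–C2. Each indole is joined to the core through C5 and carries its 1,1-dimethylallyl group on C3, with N1–H and C2–H free; that is the pattern a para-substituted arylhydrazine and an aldehyde with one α-CH2 give. A two-fold Fischer indolisation with 3,3-dimethylpent-4-enal therefore closes both five-membered rings in one operation, on a cyclohexene that already holds both stereocentres and the styryl alkene. The precursor is the (1S,2R)-bis(4-hydrazinylphenyl) compound, kept as its bis-hydrochloride; its stereocentres are set together by an enantioselective Diels–Alder reaction of an (E)-enal.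

Key step: step 9

Assumption: the (S)-configured oxazaborolidine–AlBr3 catalyst is taken, by the usual binding model for α-substituted enals (formyl group bound, s-trans enal, one face shielded by an aryl group), to leave the Cα-Re face of 3 open; should aldehyde 8 prove antipodal, the (R)-catalyst is used with nothing else changed.

**Route**

Step 1
Reactants: 1 4-bromobenzaldehyde; 2 propanal
Product: 3 (E)-3-(4-bromophenyl)-2-methylprop-2-enal
Conditions: NaOH (0.3 equiv), EtOH–H2O, 0 °C → rt, slow addition of 2
Reagents that add atoms: none
Why: Claisen–Schmidt (crossed aldol) condensation: only propanal can enolise, the non-enolisable aryl aldehyde is the acceptor, and E1cB dehydration should give the conjugated enal as its thermodynamic (E)-isomer with aryl anti to CHO, the geometry that later encodes the relative configuration.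

Step 2
Reactants: 4 3-methyl-2,5-dihydrothiophene 1,1-dioxide (3-methyl-3-sulfolene)
Product: 5 3-methyl-2-(trimethylsilyl)-2,5-dihydrothiophene 1,1-dioxide (racemic)
Conditions: LiHMDS (1.1 equiv) added to 4 and Me3SiCl (1.5 equiv), THF, −78 °C
Reagents that add atoms: chlorotrimethylsilane, C[Si](C)(C)Cl
Why: Silylation of an α-sulfonyl carbanion with in situ quench: the base should remove the C2 proton (allyl anion with charge on C2/C4, not on the methyl-bearing carbon) and Me3SiCl already present traps the anion before it can ring-open; the new stereocentre is racemic and disappears in step 3.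

Step 3
Reactants: 5 3-methyl-2-(trimethylsilyl)-2,5-dihydrothiophene 1,1-dioxide
Product: 6 (E)-trimethyl(2-methylbuta-1,3-dien-1-yl)silane
Conditions: neat, NaHCO3 (cat.), 130–140 °C, reduced pressure, diene distilled out
Reagents that add atoms: none
Why: Thermal cheletropic extrusion of SO2, suprafacial and disrotatory, in which the bulky silyl group on C2 turns outward, so the 1-silyl diene should form as the (E)-isomer that can adopt the s-cis conformation.

Step 4
Reactants: 3 (E)-3-(4-bromophenyl)-2-methylprop-2-enal; 6 (E)-trimethyl(2-methylbuta-1,3-dien-1-yl)silane (2.5 equiv)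
Product: 8 (1R,2S)-2-(4-bromophenyl)-1,4-dimethylcyclohex-3-ene-1-carbaldehyde, via 3-silyl cycloadduct 7 (not isolated)
Conditions: (S)-o-tolyl-oxazaborolidine·AlBr3 (15 mol%), CH2Cl2, −40 → −20 °C; then CF3CO2H (3 equiv), 0 °C
Reagents that add atoms: none
Why: Catalytic enantioselective Diels–Alder reaction (cationic oxazaborolidine Lewis acid) followed by SE2′ protodesilylation of the allylsilane: the 2-methyl group and the β-silicon effect make the silicon-bearing terminus of 6 the nucleophilic end, so it bonds to the aryl-bearing β-carbon of the activated enal; suprafacial addition across the (E)-alkene places aryl cis to methyl and trans to CHO; the catalyst should leave the Cα-Re face open, which sets C1 (R) and C2 (S) in the same event; γ-protonation of the allylsilane then moves the double bond to C3=C4 and erases the silyl-bearing centre, whose configuration is therefore irrelevant.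

Step 5
Reactants: 8 (1R,2S)-2-(4-bromophenyl)-1,4-dimethylcyclohex-3-ene-1-carbaldehyde; 9 diethyl (4-bromobenzyl)phosphonate
Product: 10 1-bromo-4-[(E)-2-[(1S,2R)-2-(4-bromophenyl)-1,4-dimethylcyclohex-3-en-1-yl]ethenyl]benzene
Conditions: KOtBu (1.3 equiv), THF, 0 → 50 °C
Reagents that add atoms: none
Why: Horner–Wadsworth–Emmons olefination: the aldehyde has a quaternary α-carbon and cannot enolise or epimerise, and reversible addition of the benzylic phosphonate anion followed by syn-elimination from the less hindered adduct should give the (E)-alkene, with both stereocentres untouched (the descriptors change only through CIP priorities).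

Step 6
Reactants: 10 the dibromide; 11 benzophenone hydrazone (2.3 equiv)
Product: 12 1-(diphenylmethylidene)-2-{4-[(E)-2-[(1S,2R)-2-{4-[2-(diphenylmethylidene)hydrazinyl]phenyl}-1,4-dimethylcyclohex-3-en-1-yl]ethenyl]phenyl}hydrazine
Conditions: Pd(OAc)2 (5 mol%), Xantphos (6 mol%), NaOtBu (2.8 equiv), toluene, 90 °C
Reagents that add atoms: none
Why: Two-fold Buchwald–Hartwig amination: oxidative addition into each Ar–Br bond, binding and deprotonation of the hydrazone NH2 and reductive elimination should form both C–N bonds, the diphenylmethylene group preventing double arylation, while the alkenes and stereocentres are spectators.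

Step 7
Reactants: 12 the bis(benzophenone hydrazone)
Product: 13 {4-[(E)-2-[(1S,2R)-2-(4-hydrazinylphenyl)-1,4-dimethylcyclohex-3-en-1-yl]ethenyl]phenyl}hydrazine bis(hydrochloride)
Conditions: conc. HCl–EtOH (1:6), 60 °C, Ar; toluene wash; salt filtered
Reagents that add atoms: hydrogen chloride, Cl
Why: Acid hydrolysis of a hydrazone: protonation of C=N, addition of water and expulsion of the arylhydrazine, which is held as its hydrochloride and so is protected from air oxidation while benzophenone is washed out; a short time at 60 °C should leave the trisubstituted alkene in place.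

Step 8
Reactants: 14 methyl 3,3-dimethylpent-4-enoate
Product: 15 3,3-dimethylpent-4-enal
Conditions: DIBAL-H (1.05 equiv), CH2Cl2, −78 °C; MeOH, then aq. Rochelle salt
Reagents that add atoms: none
Why: Partial ester reduction with DIBAL-H: at −78 °C the aluminium hemiacetal from one hydride transfer is stable and should release the aldehyde only on work-up, the neopentyl-like environment further disfavouring a second addition; no stereocentre is involved.

Step 9
Reactants: 13 the bis-hydrazine bis(hydrochloride); 15 3,3-dimethylpent-4-enal (2.4 equiv)
Product: 18 3-(2-methylbut-3-en-2-yl)-5-[(E)-2-[(1S,2R)-1,4-dimethyl-2-[3-(2-methylbut-3-en-2-yl)-1H-indol-5-yl]cyclohex-3-en-1-yl]ethenyl]-1H-indole (the target), via free bis-hydrazine 16 (not isolated), via bis-hydrazone 17 (not isolated)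
Conditions: EtOH–H2O (4:1), degassed, Ar, 25 °C, 1 h; then 80 °C; no added acid
Reagents that add atoms: none
Why: Each hydrazinium group releases the free hydrazine (16), which condenses with the aldehyde to the N-aryl hydrazone (17); tautomerisation through the only α-CH2 gives the ene-hydrazine, whose N-protonated form undergoes a [3,3]-sigmatropic shift that cleaves N–N and forges C3–C3a at a ring carbon ortho to nitrogen, and rearomatisation leaves an ortho-aminoaryl iminium ion. This is the Fischer indole synthesis performed twice in one flask, the closest known cases being indolisations of para-substituted arylhydrazine hydrochlorides with aldehydes bearing a single α-methylene in hot aqueous alcohol. Each pyrrole ring then closes by 5-exo-trig attack of the aniline nitrogen on the iminium carbon (N1–C2), and loss of ammonia, trapped as NH4Cl, aromatises it. No stereocentre is formed: C1 of the cyclohexene is quaternary and C2 is not enolisable, so both should be carried through unchanged. Regioselectivity is fixed by the substrate, since para substitution makes the two ortho positions of each ring equivalent (core at C5) and the aldehyde can enolise only toward its one CH2 (preformed quaternary allylic carbon at C3, C2–H free). The selectivity the step needs is chemoselectivity toward three kinds of alkene and the acid-labile 3-tert-alkylindole, and it is sought by using only the two equivalents of HCl carried by the salt, in dilute degassed solution at no more than 80 °C.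

**Compound list**

1 | 4-bromobenzaldehyde | O=Cc1ccc(Br)cc1 | starting material
2 | propanal | CCC=O | starting material
3 | (E)-3-(4-bromophenyl)-2-methylprop-2-enal | O=C/C(C)=C/c1ccc(Br)cc1 | intermediate
4 | 3-methyl-2,5-dihydrothiophene 1,1-dioxide | CC1=CCS(=O)(=O)C1 | starting material
5 | 3-methyl-2-(trimethylsilyl)-2,5-dihydrothiophene 1,1-dioxide (racemic) | CC1=CCS(=O)(=O)C1[Si](C)(C)C | intermediate
6 | (E)-trimethyl(2-methylbuta-1,3-dien-1-yl)silane | C=C/C(C)=C/[Si](C)(C)C | intermediate
7 | (1R,2S,3R)-2-(4-bromophenyl)-1,4-dimethyl-3-(trimethylsilyl)cyclohex-4-ene-1-carbaldehyde (expected C3 epimer, silyl trans to aryl; C3 is erased in the same step) | O=C[C@]1(C)CC=C(C)[C@H]([Si](C)(C)C)[C@H]1c1ccc(Br)cc1 | intermediate (not isolated)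
8 | (1R,2S)-2-(4-bromophenyl)-1,4-dimethylcyclohex-3-ene-1-carbaldehyde (aryl cis to methyl, trans to CHO) | O=C[C@]1(C)CCC(C)=C[C@H]1c1ccc(Br)cc1 | intermediate
9 | diethyl (4-bromobenzyl)phosphonate | CCOP(=O)(Cc1ccc(Br)cc1)OCC | starting material
10 | 1-bromo-4-[(E)-2-[(1S,2R)-2-(4-bromophenyl)-1,4-dimethylcyclohex-3-en-1-yl]ethenyl]benzene | Brc1ccc(/C=C/[C@]2(C)CCC(C)=C[C@H]2c2ccc(Br)cc2)cc1 | intermediate
11 | benzophenone hydrazone | NN=C(c1ccccc1)c1ccccc1 | starting material
12 | 1-(diphenylmethylidene)-2-{4-[(E)-2-[(1S,2R)-2-{4-[2-(diphenylmethylidene)hydrazinyl]phenyl}-1,4-dimethylcyclohex-3-en-1-yl]ethenyl]phenyl}hydrazine | c1ccccc1C(c1ccccc1)=NNc1ccc(/C=C/[C@]2(C)CCC(C)=C[C@H]2c2ccc(NN=C(c3ccccc3)c3ccccc3)cc2)cc1 | intermediate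
13 | {4-[(E)-2-[(1S,2R)-2-(4-hydrazinylphenyl)-1,4-dimethylcyclohex-3-en-1-yl]ethenyl]phenyl}hydrazine bis(hydrochloride) | NNc1ccc(/C=C/[C@]2(C)CCC(C)=C[C@H]2c2ccc(NN)cc2)cc1.Cl.Cl | intermediate
14 | methyl 3,3-dimethylpent-4-enoate | COC(=O)CC(C)(C)C=C | starting material
15 | 3,3-dimethylpent-4-enal | C=CC(C)(C)CC=O | intermediate
16 | {4-[(E)-2-[(1S,2R)-2-(4-hydrazinylphenyl)-1,4-dimethylcyclohex-3-en-1-yl]ethenyl]phenyl}hydrazine (free base) | NNc1ccc(/C=C/[C@]2(C)CCC(C)=C[C@H]2c2ccc(NN)cc2)cc1 | intermediate (not isolated)
17 | bis[(E)-3,3-dimethylpent-4-en-1-ylidene] hydrazone of 16 | C=CC(C)(C)C/C=N/Nc1ccc(/C=C/[C@]2(C)CCC(C)=C[C@H]2c2ccc(N/N=C/CC(C)(C)C=C)cc2)cc1 | intermediate (not isolated)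
18 | 3-(2-methylbut-3-en-2-yl)-5-[(E)-2-[(1S,2R)-1,4-dimethyl-2-[3-(2-methylbut-3-en-2-yl)-1H-indol-5-yl]cyclohex-3-en-1-yl]ethenyl]-1H-indole | C=CC(C)(C)c1c[nH]c2ccc(/C=C/[C@]3(C)CCC(C)=C[C@H]3c3ccc4[nH]cc(C(C)(C)C=C)c4c3)cc12 | target

**Step count and risk**

Total step count: 9. Longest linear sequence: 7 steps (2, 3, 4, 5, 6, 7, 9).

The three steps most likely to fail, in order of risk:

Step 4. The trisubstituted, aryl-conjugated enal may add too slowly, the catalyst may protodesilylate the diene before cycloaddition, or the two enal faces may be discriminated poorly. The fallback gives up catalytic induction for a racemic cycloaddition and a resolution. It sets out again from 3 and 6, now driven by a stoichiometric achiral Lewis acid (EtAlCl2, CH2Cl2, −78 → 0 °C), which should give 7 together with the enantiomeric allylsilane F1. Protodesilylation with CF3CO2H as before should give 8 mixed with the enantiomeric aldehyde F2. Preparative chromatography on a chiral stationary phase (amylose carbamate, SFC) separates the two, and the bromine atom allows the absolute configuration to be confirmed by anomalous-dispersion X-ray analysis. The route is rejoined at 8.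

Step 9. The acid needed for the [3,3] shift may cause loss or 3→2 migration of the tert-allyl group, migration of the ring alkene, or stalling after one indole has formed. The fallback builds both indoles under basic conditions and sets out from dibromide 10. Palladium-catalysed coupling with ammonia (Pd/Josiphos-type ligand, NH3 in dioxane, NaOtBu) should give the bis-aniline F3. Iodination ortho to each amino group (BnMe3N·ICl2, CaCO3, CH2Cl2–MeOH; the para positions are blocked) should give the bis(2-iodoaniline) F4. A two-fold palladium-catalysed annulation of F4 with aldehyde 15 (Pd(OAc)2, DABCO, DMF, 85 °C; enamine formation, oxidative addition, intramolecular Heck-type C3–C3a closure) then arrives at 18.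

Step 7. Hydrazone cleavage may be incomplete under conditions gentle enough for the ring alkene, that alkene may be hydrochlorinated or may migrate, or the hydrazine may oxidise during isolation. The fallback installs the N–N unit without a protecting group and sets out from dibromide 10. Direct palladium-catalysed mono-arylation of hydrazine (N2H4·H2O in excess, Pd/CyPF-tBu, KOH, dioxane, 100 °C) should give the bis-hydrazine under basic conditions. Brief treatment with HCl in ether at 0 °C precipitates the same salt, returning to the route at 13.

**Further compounds**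

F1 | step 4 | (1S,2R,3S)-2-(4-bromophenyl)-1,4-dimethyl-3-(trimethylsilyl)cyclohex-4-ene-1-carbaldehyde (enantiomer of 7) | O=C[C@@]1(C)CC=C(C)[C@@H]([Si](C)(C)C)[C@@H]1c1ccc(Br)cc1
F2 | step 4 | (1S,2R)-2-(4-bromophenyl)-1,4-dimethylcyclohex-3-ene-1-carbaldehyde (enantiomer of 8) | O=C[C@@]1(C)CCC(C)=C[C@@H]1c1ccc(Br)cc1
F3 | step 9 | 4-[(E)-2-[(1S,2R)-2-(4-aminophenyl)-1,4-dimethylcyclohex-3-en-1-yl]ethenyl]aniline | Nc1ccc(/C=C/[C@]2(C)CCC(C)=C[C@H]2c2ccc(N)cc2)cc1
F4 | step 9 | 4-[(E)-2-[(1S,2R)-2-(4-amino-3-iodophenyl)-1,4-dimethylcyclohex-3-en-1-yl]ethenyl]-2-iodoaniline | Nc1ccc(/C=C/[C@]2(C)CCC(C)=C[C@H]2c2ccc(N)c(I)c2)cc1I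
F0 | step 7 | none | none
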